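1. Compare larch with oak, and give each run a load λ: substrate squared times mol%, relative to the flask. Oak has 0.250, larch 4.00, alder 0.480.

| flask | substrate | gas phase | catalyst | remark | time |
|---|---|---|---|---|---|
| oak | 0.75 M | 200 mM (held) | 2.5 mol% | run made earlier |  |
| larch | 3 M | 200 mM (held) | 2.5 mol% | run made earlier |  |
| alder | 1.5 M | 200 mM (held) | 1.2 mol% | run made earlier |  |
| flask | 1.5 M | 200 mM (held) | 2.5 mol% |  | 80 min |

| run | time / min | target / % |
|---|---|---|
| oak | 10.0 | 9.9 |
| oak | 20.0 | 19.6 |
| oak | 30.0 | 25.2 |
| oak | 40.0 | 28.4 |
| oak | 50.0 | 29.6 |
| oak | 60.0 | 27.9 |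
| larch | 4.00 | 3.0 |
| larch | 12.0 | 10.2 |
| larch | 25.0 | 17.8 |
| larch | 40.0 | 27.5 |
| larch | 50.0 | 33.1 |
| larch | 60.0 | 37.4 |
| alder | 6.00 | 4.4 |
| alder | 15.0 | 11.2 |
| alder | 30.0 | 18.9 |
| alder | 50.0 | 25.0 |
| alder | 60.0 | 25.7 |

(each reading ± 0.5 percentage points)

1. how much target there is at 80 min, in percent of the substrate charged
2. concentration of dissolved gas in solution at 8.0 min, in percent of saturation
3. the change that raises the amount of target at 80 min, in percent of the substrate charged most ("none" if none brings more than 2 percentage points) (dawn / summer / dusk / none)
4. amount of target at 80 min, in percent of the substrate charged, after summer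

- dawn: doubling the transfer coefficient of the gas phase, all else as stated
- summer: doubling the amount of catalyst, all else as stated
- dusk: doubling the saturation concentration of gas phase, all else as stated

- at the start none of the gas phase is in solution

2. Apply the bench rule: with dissolved gas held at saturation, the rate follows catalyst times substrate (pseudo-first-order in substrate at fixed catalyst). Larch should then outrun oak 16.0 times.

3. Read the first rates of target. Oak gives 7.43 mM min⁻¹, larch 25.5 mM min⁻¹, a ratio of 3.43, which is smaller than the rule promised. So treat dissolved gas as the concentration that sets the order.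

4. Give gas transfer a ceiling T and define the gas number n, the catalyst's demand at saturation over T for the flask's charge. Write x = nλ, scaled by the fraction of substrate remaining. Then rate = T·x/(1+x), and the share of saturation is 1/(1+x). Oak and larch give n = 1.29 and T = 30.4 mM min⁻¹. The border is x = 1: above it transfer is the rate-limiting step, below it the bench rule returns. Check on alder: this predicts 11.6 mM min⁻¹, and the reading gives 11.0 mM min⁻¹. The flask starts just past the border, and I reckon a share of 43.7%.

5. The forecast says 44%, a share of 36%, summer, and 62%. Its share is lower than mine and comes from its own transfer fit, which in its words means “dissolved gas sits at about 35–37% of saturation”.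

    gas phase ⇌ dissolved gas, rate k1*(csat - [dissolved gas]) (kL = 0.220 min⁻¹)
    substrate + dissolved gas + catalyst → catalyst + target (k = 10.0 M⁻² min⁻¹)
    target → over-reaction product (k = 0.00580 min⁻¹)
    substrate + dissolved gas → uncatalysed product (k = 0.230 M⁻¹ min⁻¹)
    target + catalyst ⇌ isomer of the product + catalyst, rate k5*[catalyst]*[target] forward; the back reaction follows from the equilibrium constant (K = 0.400, k = 0.580 M⁻¹ min⁻¹)

6. The flask gives 34.8% target, a share of 22.0%, and summer as best at 42.5%. At 8.00 min the flask holds 9.21% target beside 6.17% uncatalysed product. Read n again from that share, with 83.8% substrate remaining: it comes to 4.23, larger than my 1.29. Carry it to 40.0 min, where 23.8% substrate remains: it gives a share of 49.8%, and the flask stands at 47.5%.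

Readings and results were generated by integration for substances that don't exist; noise was put on by code.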